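**Retrosynthetic overview**
- The cyclopropane is made last, by cyclopropanation of the ring cis-alkene of a cyclooctadiene-fused butenolide; that alkene comes from a ring ketone (enol triflate, then reduction).
- The eight-membered ring and the butenolide come from a two-carbon ring expansion: a propargylic C≡C is inserted into the C(=O)–Cα bond of a cyclohexanone β-keto ester, and the product lactonises.
- The cyclohexanone β-keto ester comes from Dieckmann closure of an ester enolate onto a γ-lactone, which also frees the oxygen that carries the acetate.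
- The lactone comes from a vinylogous Mukaiyama–Michael addition of 3-methyl-2-silyloxyfuran to a γ-branched enal (sets the two adjacent ring stereocentres); the enal comes from Cu-catalysed allylic alkylation of crotyl bromide with homoprenyl Grignard (sets the side-chain centre), hydroformylation and dehydrogenation.
- Ring order: γ-lactone (temporary) → cyclohexanone → cyclooctenone with butenolide → cyclopropane.

Assumption: locants for 18–20 follow cycloocta[c]furan-1(3H)-one numbering (C1 lactone C=O, C3 OCH2, C5 ketone carbon, C6 methyl-bearing, C8 acetoxy-bearing, C9 side-chain-bearing); the sense of induction of each chiral catalyst (steps 1 and 5) is assigned by analogy and the antipodal catalyst is used if it proves reversed.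

**Step 1**
Reactants: 1 (E)-1-bromobut-2-ene; 2 5-bromo-2-methylpent-2-ene
Product: 4 (R)-3,7-dimethylocta-1,6-diene, via (4-methylpent-3-en-1-yl)magnesium bromide 3 (not isolated)
Conditions: Mg, THF (2 → 3); then 1, CuBr·SMe2 (2 mol %), (S,S)-Taniaphos (2.4 mol %), CH2Cl2, −78 °C
Reagents that add atoms: none
Why: Cu-catalysed asymmetric allylic alkylation (SN2′) of an (E)-allylic bromide with an alkyl Grignard is γ-selective, and the chiral ferrocenyl diphosphine sets the new C3 stereocentre (R).

**Step 2**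
Reactants: 4 (R)-3,7-dimethylocta-1,6-diene
Product: 5 (R)-4,8-dimethylnon-7-enal
Conditions: Rh(acac)(CO)2 (0.5 mol %), Xantphos (2 mol %), CO/H2 (1:1, 10 bar), toluene, 70 °C
Reagents that add atoms: carbon monoxide [C-]#[O+]
Why: Rh/Xantphos hydroformylation is linear-selective for the monosubstituted alkene and leaves the trisubstituted alkene and the allylic stereocentre untouched.

**Step 3**
Reactants: 5 (R)-4,8-dimethylnon-7-enal
Product: 6 (R,E)-4,8-dimethylnona-2,7-dienal
Conditions: IBX (1.5 equiv), DMSO, 70 °C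
Reagents that add atoms: none
Why: IBX dehydrogenation of an aldehyde gives the (E)-enal under non-basic conditions, so the γ-stereocentre is kept.

**Step 4**
Reactants: 7 3-methylfuran-2(5H)-one
Product: 8 3-methyl-2-(trimethylsilyloxy)furan
Conditions: TMSOTf, Et3N, CH2Cl2, 0 °C
Reagents that add atoms: trimethylsilyl triflate C[Si](C)(C)OS(=O)(=O)C(F)(F)F
Why: soft enolisation and O-silylation of the butenolide gives the aromatic 2-silyloxyfuran (silyl dienol ether formation).

**Step 5**
Reactants: 6 (R,E)-4,8-dimethylnona-2,7-dienal; 8 3-methyl-2-(trimethylsilyloxy)furan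
Product: 9 (3R,4R)-4,8-dimethyl-3-[(2S)-4-methyl-5-oxo-2,5-dihydrofuran-2-yl]non-7-enal
Conditions: (2R,5R)-5-benzyl-2-tert-butyl-3-methylimidazolidin-4-one·TfOH (20 mol %), CHCl3, H2O (2 equiv), −40 °C
Reagents that add atoms: none
Why: iminium-catalysed vinylogous Mukaiyama–Michael addition in which the imidazolidinone shields one face of the (E)-iminium so the furan C5 adds to the β-Si face (sets C3 = R), and the open transition state of the strong-acid protocol gives the furanone C2 = S diastereomer (ring O and side-chain branch anti along the extended chain).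

**Step 6**
Reactants: 9 (3R,4R)-4,8-dimethyl-3-[(2S)-4-methyl-5-oxo-2,5-dihydrofuran-2-yl]non-7-enal
Product: 11 methyl (3R,4R)-4,8-dimethyl-3-[(2S)-4-methyl-5-oxo-2,5-dihydrofuran-2-yl]non-7-enoate, via carboxylic acid 10 (not isolated)
Conditions: NaClO2, NaH2PO4, 2-methylbut-2-ene, t-BuOH/H2O, 0 °C; then TMSCHN2, PhMe/MeOH, 0 °C
Reagents that add atoms: sodium chlorite [Na+].[O-]Cl=O; trimethylsilyldiazomethane C[Si](C)(C)C=[N+]=[N-]
Why: Pinnick oxidation (buffered, with a hypochlorite scavenger that protects the alkenes) followed by diazoalkane esterification avoids base, so the acidic butenolide γ-centre is not epimerised.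

**Step 7**
Reactants: 11 methyl (3R,4R)-4,8-dimethyl-3-[(2S)-4-methyl-5-oxo-2,5-dihydrofuran-2-yl]non-7-enoate
Product: 12 methyl (3R,4R)-4,8-dimethyl-3-[(2R,4R)-4-methyl-5-oxooxolan-2-yl]non-7-enoate
Conditions: NaBH4, NiCl2·6H2O (0.3 equiv), MeOH, −20 → 0 °C
Reagents that add atoms: none
Why: nickel boride conjugate reduction touches only the conjugated C=C and delivers hydrogen anti to the C2 substituent, giving mainly the cis-2,4-disubstituted lactone (new centre 4R, which is in any case equilibrated in step 8).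

**Step 8**
Reactants: 12 methyl (3R,4R)-4,8-dimethyl-3-[(2R,4R)-4-methyl-5-oxooxolan-2-yl]non-7-enoate
Product: 14 methyl (3R,5R,6S)-5-acetoxy-3-methyl-6-[(2R)-6-methylhept-5-en-2-yl]-2-oxocyclohexane-1-carboxylate (C1 epimers/enol), via dilithium alkoxide enolate 13 (not isolated)
Conditions: LiHMDS (2.3 equiv), THF, −78 → 0 °C; Ac2O (1.1 equiv), −78 °C; aq. NH4Cl; then DBU (0.2 equiv), PhMe, 40 °C
Reagents that add atoms: acetic anhydride CC(=O)OC(C)=O
Why: Dieckmann-type intramolecular Claisen condensation of the ester enolate onto the lactone carbonyl gives the β-keto ester as its stable enolate and releases the C5 alkoxide, which is acetylated in preference to the chelated enolate; DBU equilibrates C3 to the equatorial methyl (trans to the axial acetoxy), while C5 and C6 come unchanged from step 5.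

**Step 9**
Reactants: 14 methyl (3R,5R,6S)-5-acetoxy-3-methyl-6-[(2R)-6-methylhept-5-en-2-yl]-2-oxocyclohexane-1-carboxylate; 15 trimethyl(prop-2-yn-1-yloxy)silane
Product: 18 (6R,8R,9S)-6-methyl-9-[(2R)-6-methylhept-5-en-2-yl]-1,5-dioxo-1,3,4,5,6,7,8,9-octahydrocycloocta[c]furan-8-yl acetate, via TMS-ether keto ester 16 (not isolated), via hydroxy ester 17 (not isolated)
Conditions: [ReBr(CO)3(thf)]2 (5 mol %), BnNC (10 mol %), toluene, 60 °C; then 1 M HCl, THF, rt
Reagents that add atoms: none
Why: Proposed new method: Re(I)-catalysed insertion of the C≡C of a propargylic silyl ether into the ketone–α-carbon bond of a hindered, acyloxy-substituted cyclohexanone β-keto ester with lactonisation in the same flask has not been shown; the chelated rhenium enolate should add to the terminal alkyne at its internal carbon, the alkenyl–rhenium then adds to the ring ketone, and the strained cyclobutenolate opens by retro-aldol cleavage (a stepwise, non-concerted 6→8 ring expansion) to the ring (Z)-enoate whose cis CH2OSi and CO2Me groups close to the butenolide once the silyl ether is hydrolysed; no stereocentre is formed and C6, C8 and C9 are not touched under the neutral conditions; the closest known reaction is the rhenium-catalysed two-carbon ring expansion of simple cyclic β-keto esters with terminal alkynes.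

**Step 10**
Reactants: 18 (6R,8R,9S)-6-methyl-9-[(2R)-6-methylhept-5-en-2-yl]-1,5-dioxo-1,3,4,5,6,7,8,9-octahydrocycloocta[c]furan-8-yl acetate
Product: 19 (6R,8R,9S)-8-acetoxy-6-methyl-9-[(2R)-6-methylhept-5-en-2-yl]-1-oxo-1,3,6,7,8,9-hexahydrocycloocta[c]furan-5-yl trifluoromethanesulfonate
Conditions: Tf2O, i-Pr2NEt, CH2Cl2, −78 °C
Reagents that add atoms: triflic anhydride O=S(=O)(OS(=O)(=O)C(F)(F)F)C(F)(F)F
Why: the C4 methylene is doubly activated (α to the ketone and vinylogous to the lactone), so soft enolisation and O-triflation go only towards C4 and give the conjugated dienyl triflate without disturbing C6.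

**Step 11**
Reactants: 19 (6R,8R,9S)-8-acetoxy-6-methyl-9-[(2R)-6-methylhept-5-en-2-yl]-1-oxo-1,3,6,7,8,9-hexahydrocycloocta[c]furan-5-yl trifluoromethanesulfonate
Product: 20 (6R,8R,9S)-6-methyl-9-[(2R)-6-methylhept-5-en-2-yl]-1-oxo-1,3,6,7,8,9-hexahydrocycloocta[c]furan-8-yl acetate
Conditions: Pd(OAc)2 (5 mol %), PPh3 (10 mol %), HCO2H, Et3N, DMF, 60 °C
Reagents that add atoms: none
Why: Pd-catalysed formate reduction of a vinyl triflate (oxidative addition, hydride transfer, reductive elimination) replaces OTf by H and leaves the acetate, lactone and alkenes alone.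

**Step 12**
Reactants: 20 (6R,8R,9S)-6-methyl-9-[(2R)-6-methylhept-5-en-2-yl]-1-oxo-1,3,6,7,8,9-hexahydrocycloocta[c]furan-8-yl acetate
Product: 21 acetoxycrenulide (target CNP0018922.1)
Conditions: CH2N2 (Et2O solution, excess), Pd(OAc)2 (5 mol %), Et2O/CH2Cl2, 0 °C
Reagents that add atoms: diazomethane C=[N+]=[N-]
Why: Pd-catalysed cyclopropanation with diazomethane reacts only at the least substituted, conjugated cis-alkene (the trisubstituted side-chain alkene and the tetrasubstituted butenolide alkene are inert) and is expected to add CH2 syn from the face anti to the adjacent C6 methyl, which is the face of the acetoxy group, setting both cyclopropane centres.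

**Compound list**
1 | (E)-1-bromobut-2-ene | C/C=C/CBr | starting material
2 | 5-bromo-2-methylpent-2-ene | CC(C)=CCCBr | starting material
3 | (4-methylpent-3-en-1-yl)magnesium bromide | CC(C)=CCC[Mg]Br | intermediate
4 | (R)-3,7-dimethylocta-1,6-diene | C=C[C@H](C)CCC=C(C)C | intermediate
5 | (R)-4,8-dimethylnon-7-enal | O=CCC[C@H](C)CCC=C(C)C | intermediate
6 | (R,E)-4,8-dimethylnona-2,7-dienal | O=C/C=C/[C@H](C)CCC=C(C)C | intermediate
7 | 3-methylfuran-2(5H)-one | CC1=CCOC1=O | starting material
8 | 3-methyl-2-(trimethylsilyloxy)furan | Cc1ccoc1O[Si](C)(C)C | intermediate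
9 | (3R,4R)-4,8-dimethyl-3-[(2S)-4-methyl-5-oxo-2,5-dihydrofuran-2-yl]non-7-enal | O=CC[C@@H]([C@@H]1OC(=O)C(C)=C1)[C@H](C)CCC=C(C)C | intermediate
10 | (3R,4R)-4,8-dimethyl-3-[(2S)-4-methyl-5-oxo-2,5-dihydrofuran-2-yl]non-7-enoic acid | OC(=O)C[C@@H]([C@@H]1OC(=O)C(C)=C1)[C@H](C)CCC=C(C)C | intermediate
11 | methyl (3R,4R)-4,8-dimethyl-3-[(2S)-4-methyl-5-oxo-2,5-dihydrofuran-2-yl]non-7-enoate | COC(=O)C[C@@H]([C@@H]1OC(=O)C(C)=C1)[C@H](C)CCC=C(C)C | intermediate
12 | methyl (3R,4R)-4,8-dimethyl-3-[(2R,4R)-4-methyl-5-oxooxolan-2-yl]non-7-enoate | COC(=O)C[C@@H]([C@@H]1OC(=O)[C@H](C)C1)[C@H](C)CCC=C(C)C | intermediate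
13 | dilithium salt (C5 alkoxide and β-keto ester enolate) of methyl (3R,5R,6S)-5-hydroxy-3-methyl-6-[(2R)-6-methylhept-5-en-2-yl]-2-oxocyclohexane-1-carboxylate | [Li+].[Li+].COC(=O)C1=C([O-])[C@H](C)C[C@@H]([O-])[C@H]1[C@H](C)CCC=C(C)C | intermediate
14 | methyl (3R,5R,6S)-5-acetoxy-3-methyl-6-[(2R)-6-methylhept-5-en-2-yl]-2-oxocyclohexane-1-carboxylate (C1 epimers/enol) | COC(=O)C1C(=O)[C@H](C)C[C@@H](OC(C)=O)[C@H]1[C@H](C)CCC=C(C)C | intermediate
15 | trimethyl(prop-2-yn-1-yloxy)silane | C#CCO[Si](C)(C)C | starting material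
16 | methyl (5R,7R,8S)-7-acetoxy-5-methyl-8-[(2R)-6-methylhept-5-en-2-yl]-4-oxo-2-[(trimethylsilyloxy)methyl]cyclooct-1-ene-1-carboxylate | COC(=O)/C1=C(CO[Si](C)(C)C)/CC(=O)[C@H](C)C[C@@H](OC(C)=O)[C@H]1[C@H](C)CCC=C(C)C | intermediate
17 | methyl (5R,7R,8S)-7-acetoxy-2-(hydroxymethyl)-5-methyl-8-[(2R)-6-methylhept-5-en-2-yl]-4-oxocyclooct-1-ene-1-carboxylate | COC(=O)/C1=C(CO)/CC(=O)[C@H](C)C[C@@H](OC(C)=O)[C@H]1[C@H](C)CCC=C(C)C | intermediate
18 | (6R,8R,9S)-6-methyl-9-[(2R)-6-methylhept-5-en-2-yl]-1,5-dioxo-1,3,4,5,6,7,8,9-octahydrocycloocta[c]furan-8-yl acetate | CC(=O)O[C@@H]1C[C@@H](C)C(=O)CC2=C(C(=O)OC2)[C@@H]1[C@H](C)CCC=C(C)C | intermediate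
19 | (6R,8R,9S)-8-acetoxy-6-methyl-9-[(2R)-6-methylhept-5-en-2-yl]-1-oxo-1,3,6,7,8,9-hexahydrocycloocta[c]furan-5-yl trifluoromethanesulfonate | CC(=O)O[C@@H]1C[C@@H](C)/C(OS(=O)(=O)C(F)(F)F)=C\C2=C(C(=O)OC2)[C@@H]1[C@H](C)CCC=C(C)C | intermediate
20 | (6R,8R,9S)-6-methyl-9-[(2R)-6-methylhept-5-en-2-yl]-1-oxo-1,3,6,7,8,9-hexahydrocycloocta[c]furan-8-yl acetate | CC(=O)O[C@@H]1C[C@@H](C)/C=C\C2=C(C(=O)OC2)[C@@H]1[C@H](C)CCC=C(C)C | intermediate
21 | acetoxycrenulide (CNP0018922.1) | CC(=O)O[C@@H]1C[C@@H](C)[C@@H]2C[C@@H]2C2=C(C(=O)OC2)[C@@H]1[C@H](C)CCC=C(C)C | target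

**Step count**
Total: 12 steps. Longest linear sequence: 11 steps (1, 2, 3, 5, 6, 7, 8, 9, 10, 11, 12); step 4 is a one-step side branch.

**Three steps most likely to fail**

Step 9 (the proposed new ring expansion). The α-carbon of 14 is flanked by a branched substituent, and neither a propargylic ether nor in-flask lactonisation has been shown in this rhenium chemistry; simple α-alkenylation without C–C cleavage is the likely competing path. The fallback uses known chemistry, sets out from 14 and comes back at 17 (which closes to 18). 14 is treated with methyl 4-(trimethylsilyloxy)but-2-ynoate and Cs2CO3 in MeCN: Michael addition of the β-keto ester to the activated alkyne, closure of the vinyl anion onto the ring ketone and retro-aldol opening (the classical acetylenic-ester two-carbon ring enlargement of 2-carboalkoxycycloalkanones) give dimethyl (5R,7R,8S)-7-acetoxy-5-methyl-8-[(2R)-6-methylhept-5-en-2-yl]-4-oxo-2-[(trimethylsilyloxy)methyl]cyclooct-1-ene-1,3-dicarboxylate F4. Krapcho dealkoxycarbonylation (LiCl, wet DMSO, 120 °C) removes the extra ester at the β-keto ester carbon and frees the alcohol to give 17, which lactonises to 18 on acidic work-up.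

Step 5 (Mukaiyama–Michael). The enal is γ-branched and chiral, the required diastereomer is the one obtained under the less general strong-acid protocol, and the dienamine pathway could erode the γ-centre. The fallback sets out from 6 (with 8) and comes back at 11. Pinnick oxidation of 6 gives (R,E)-4,8-dimethylnona-2,7-dienoic acid F1. Acylation of oxazolidin-2-one through the pivaloyl mixed anhydride (PivCl, Et3N, LiCl) gives 3-[(R,E)-4,8-dimethylnona-2,7-dienoyl]oxazolidin-2-one F2. A chiral Lewis-acid-catalysed vinylogous Mukaiyama–Michael addition of 8 to this bidentate acceptor (Cu(OTf)2/t-Bu-box, CH2Cl2, −20 °C; the anti-selective mode for 3-enoyl-oxazolidinones) gives 3-{(3R,4R)-4,8-dimethyl-3-[(2S)-4-methyl-5-oxo-2,5-dihydrofuran-2-yl]non-7-enoyl}oxazolidin-2-one F3. Methanolysis with MeOMgBr at 0 °C gives 11.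

Step 12 (cyclopropanation). Face selectivity on the flexible eight-membered diene rests on steric control by the C6 methyl only, and uncatalysed dipolar addition of diazomethane to the dienyl lactone is possible. The fallback sets out from 20 and comes back at 21. K2CO3/MeOH removes the acetate to give (6R,8R,9S)-8-hydroxy-6-methyl-9-[(2R)-6-methylhept-5-en-2-yl]-6,7,8,9-tetrahydrocycloocta[c]furan-1(3H)-one F5. A hydroxyl-directed Simmons–Smith reaction (Et2Zn, CH2I2, CH2Cl2, 0 °C; the zinc alkoxide delivers the carbenoid to the ring alkene on its own face and faster than to the remote side-chain alkene) gives the cyclopropyl alcohol, deacetyl-acetoxycrenulide F6. Ac2O/pyridine/DMAP then gives 21.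

**Further compounds**
F1 | step 5 | (R,E)-4,8-dimethylnona-2,7-dienoic acid | OC(=O)/C=C/[C@H](C)CCC=C(C)C
F2 | step 5 | 3-[(R,E)-4,8-dimethylnona-2,7-dienoyl]oxazolidin-2-one | O=C(/C=C/[C@H](C)CCC=C(C)C)N1CCOC1=O
F3 | step 5 | 3-{(3R,4R)-4,8-dimethyl-3-[(2S)-4-methyl-5-oxo-2,5-dihydrofuran-2-yl]non-7-enoyl}oxazolidin-2-one | O=C(C[C@@H]([C@@H]1OC(=O)C(C)=C1)[C@H](C)CCC=C(C)C)N1CCOC1=O
F4 | step 9 | dimethyl (5R,7R,8S)-7-acetoxy-5-methyl-8-[(2R)-6-methylhept-5-en-2-yl]-4-oxo-2-[(trimethylsilyloxy)methyl]cyclooct-1-ene-1,3-dicarboxylate (C3 epimers) | COC(=O)/C1=C(CO[Si](C)(C)C)/C(C(=O)OC)C(=O)[C@H](C)C[C@@H](OC(C)=O)[C@H]1[C@H](C)CCC=C(C)C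
F5 | step 12 | (6R,8R,9S)-8-hydroxy-6-methyl-9-[(2R)-6-methylhept-5-en-2-yl]-6,7,8,9-tetrahydrocycloocta[c]furan-1(3H)-one | O[C@@H]1C[C@@H](C)/C=C\C2=C(C(=O)OC2)[C@@H]1[C@H](C)CCC=C(C)C
F6 | step 12 | deacetyl-acetoxycrenulide (C8 alcohol of 21) | O[C@@H]1C[C@@H](C)[C@@H]2C[C@@H]2C2=C(C(=O)OC2)[C@@H]1[C@H](C)CCC=C(C)C
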